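## Retrosynthetic overview

1. The seven-membered ring is closed last, by ring-closing metathesis between a vinyl group on the quaternary ring carbon and the vinyl group of a tertiary allylic carbinol side chain; the ring vinyl is unmasked from an ethynyl group just before.
2. The ester comes from acylation of the only secondary hydroxyl with silyl-protected 4-hydroxybenzoyl chloride (fragment C).
3. The isopropyl carbinol comes from organocerium addition to a cyclopentanone; the bond between ring and side chain comes from an anti-selective boron aldol of fragment A (silyl enol ether of (R)-3-alkynyl-3-methylcyclopentanone) with fragment B ((R)-3-methyl-3-silyloxypent-4-enal).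
4. Fragment A: copper-catalysed asymmetric conjugate methylation of a 3-alkynylcyclopentenone made from cyclopentane-1,3-dione. Fragment B: Sharpless epoxidation and hydride opening of (E)-3-methylpent-2-en-4-yn-1-ol.
5. Ring order: the five-membered ring is present from the start; the seven-membered ring is formed in the final step.

Assumption: the sense of induction of the chiral carbene ligand in step 3 is fixed by a test run and the ligand enantiomer that gives the (R)-configured enolate is used; a one-pot sequence counts as one step.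

## Route

**Fragment A**

Step 1
Reactants: 1 cyclopentane-1,3-dione
Product: 2 3-ethoxycyclopent-2-en-1-one
Conditions: EtOH, p-TsOH·H2O (cat.), toluene, reflux, Dean–Stark
Reagents that add atoms: ethanol (CCO)
Why: Acid-catalysed vinylogous esterification of the symmetric 1,3-dione, driven by azeotropic removal of water; no stereocentre is formed.

Step 2
Reactants: 2 3-ethoxycyclopent-2-en-1-one; 3 ethynyl(triethyl)silane
Product: 6 3-[(triethylsilyl)ethynyl]cyclopent-2-en-1-one, via lithium (triethylsilyl)acetylide 4 (not isolated), via tertiary alkynyl carbinol 5 (not isolated)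
Conditions: 3, n-BuLi, THF, −78 °C; then 2, −78 → 0 °C; then 1 M aq. HCl, rt
Reagents that add atoms: water (O)
Why: Stork–Danheiser transposition, in which 1,2-addition of the acetylide to the vinylogous ester is followed by acid hydrolysis of the enol ether and loss of the tertiary hydroxyl to give the 3-alkynyl enone; no stereocentre is formed.

Step 3
Reactants: 6 3-[(triethylsilyl)ethynyl]cyclopent-2-en-1-one
Product: 8 trimethyl({(3R)-3-methyl-3-[(triethylsilyl)ethynyl]cyclopent-1-en-1-yl}oxy)silane, via bromomagnesium enolate 7 (not isolated)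
Conditions: MeMgBr (1.2 equiv), Cu(OTf)2 (3 mol %), chiral imidazolinium salt (carbene ligand precursor, 4 mol %), Et2O, −30 °C; then Me3SiCl, Et3N, HMPA, −30 °C → rt
Reagents that add atoms: methylmagnesium bromide, MeMgBr (C[Mg]Br); chlorotrimethylsilane (C[Si](C)(C)Cl)
Why: Copper-catalysed asymmetric conjugate addition in which the chiral carbene–copper complex selects the enone face and so sets the quaternary centre (R), the silyl cap disfavours 1,6-attack at the alkyne terminus, and silylation of the magnesium enolate locks the enolate on the side of the quaternary carbon.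

**Fragment B**

Step 4
Reactants: 9 (2E)-3-methylpent-2-en-4-yn-1-ol
Product: 10 [(2S,3S)-3-ethynyl-3-methyloxiran-2-yl]methanol
Conditions: Ti(OiPr)4 (10 mol %), L-(+)-diethyl tartrate (12 mol %), t-BuOOH (2 equiv), 4 Å MS, CH2Cl2, −20 °C
Reagents that add atoms: tert-butyl hydroperoxide (CC(C)(C)OO)
Why: Sharpless asymmetric epoxidation, in which the titanium–L-tartrate complex delivers oxygen to one face of the E-allylic alcohol and thereby fixes the future tertiary carbinol carbon (3S in the epoxide).

Step 5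
Reactants: 10 [(2S,3S)-3-ethynyl-3-methyloxiran-2-yl]methanol
Product: 12 (3R)-3-methylpent-4-ene-1,3-diol, via alkyne-diol aluminate 11 (not isolated)
Conditions: NaAlH2(OCH2CH2OMe)2 (3.5 equiv), THF, 0 °C → rt; aq. potassium sodium tartrate
Reagents that add atoms: none
Why: Hydroxyl-directed hydride opening of the 2,3-epoxy alcohol at C2 gives the 1,3-diol with the tertiary C–O bond untouched (retention; the descriptor becomes R by priority change only), and the resulting tertiary propargylic alkoxide directs trans-hydroalumination of the terminal alkyne to the vinyl group.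

Step 6
Reactants: 12 (3R)-3-methylpent-4-ene-1,3-diol
Product: 13 (3R)-3-methyl-1,3-bis(triethylsilyloxy)pent-4-ene
Conditions: Et3SiOTf (2.3 equiv), 2,6-lutidine, CH2Cl2, −78 → 0 °C
Reagents that add atoms: triethylsilyl trifluoromethanesulfonate (CC[Si](CC)(CC)OS(=O)(=O)C(F)(F)F)
Why: Silyl triflate silylation caps both hydroxyls, the hindered tertiary allylic one included, without touching the stereocentre.

Step 7
Reactants: 13 (3R)-3-methyl-1,3-bis(triethylsilyloxy)pent-4-ene
Product: 14 (3R)-3-methyl-3-(triethylsilyloxy)pent-4-enal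
Conditions: (COCl)2, DMSO, CH2Cl2, −78 → −30 °C; then Et3N, −78 °C → rt
Reagents that add atoms: none
Why: Swern oxidation in which the activated sulfoxide attacks only the unhindered primary silyl ether and turns it directly into the aldehyde, while the tertiary silyl ether stays in place.

**Fragment C**

Step 8
Reactants: 15 4-hydroxybenzoic acid
Product: 17 4-[(tert-butyldimethylsilyl)oxy]benzoic acid, via bis-silylated benzoate 16 (not isolated)
Conditions: t-BuMe2SiCl (2.3 equiv), imidazole, DMF, rt; then AcOH, THF/H2O, rt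
Reagents that add atoms: tert-butyldimethylsilyl chloride (CC(C)(C)[Si](C)(C)Cl)
Why: Silylation of phenol and acid followed by selective hydrolysis of the labile silyl ester leaves only the phenol protected.

Step 9
Reactants: 17 4-[(tert-butyldimethylsilyl)oxy]benzoic acid
Product: 18 4-[(tert-butyldimethylsilyl)oxy]benzoyl chloride
Conditions: (COCl)2, DMF (cat.), CH2Cl2, 0 °C → rt; used crude
Reagents that add atoms: oxalyl chloride (ClC(=O)C(=O)Cl)
Why: Vilsmeier-type activation converts the acid into the acid chloride, and the aryl silyl ether tolerates the brief exposure to HCl.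

**Fragment union and endgame**

Step 10
Reactants: 8 trimethyl({(3R)-3-methyl-3-[(triethylsilyl)ethynyl]cyclopent-1-en-1-yl}oxy)silane; 14 (3R)-3-methyl-3-(triethylsilyloxy)pent-4-enal
Product: 21 (2S,3R)-2-[(1S,3R)-1-hydroxy-3-methyl-3-(triethylsilyloxy)pent-4-en-1-yl]-3-methyl-3-[(triethylsilyl)ethynyl]cyclopentan-1-one, via lithium enolate 19 (not isolated), via dibutylboron enolate 20 (not isolated)
Conditions: MeLi (1.05 equiv), THF, 0 °C; n-Bu2BOTf (1.1 equiv), −78 °C; then 14, −78 → −40 °C; pH 7 buffer, MeOH, 30% H2O2, 0 °C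
Reagents that add atoms: none
Why: Boron-mediated aldol addition through a Zimmerman–Traxler chair, in which the ring-locked E-enolate gives the anti aldol (carbinol centre S) and the aldehyde approaches the enolate carbon on the face of the slim, rod-like alkynyl group, anti to the methyl group (ring centre 2S).

Step 11
Reactants: 21 (2S,3R)-2-[(1S,3R)-1-hydroxy-3-methyl-3-(triethylsilyloxy)pent-4-en-1-yl]-3-methyl-3-[(triethylsilyl)ethynyl]cyclopentan-1-one
Product: 22 (1R,2S,3R)-2-[(1S,3R)-1-hydroxy-3-methyl-3-(triethylsilyloxy)pent-4-en-1-yl]-3-methyl-1-(propan-2-yl)-3-[(triethylsilyl)ethynyl]cyclopentan-1-ol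
Conditions: i-PrLi (3.5 equiv), anhydrous CeCl3 (3.6 equiv), THF, −78 °C; then 21, −78 → −40 °C; aq. NH4Cl
Reagents that add atoms: isopropyllithium, i-PrLi (CC(C)[Li])
Why: Organocerium (Imamoto) 1,2-addition, non-basic enough to suppress enolisation, retro-aldol and reduction, attacks the ketone face opposite the adjacent side chain and its cerium-bound alkoxide, giving the tertiary alcohol (1R) with the hydroxyl cis to the side chain.

Step 12
Reactants: 22 (1R,2S,3R)-2-[(1S,3R)-1-hydroxy-3-methyl-3-(triethylsilyloxy)pent-4-en-1-yl]-3-methyl-1-(propan-2-yl)-3-[(triethylsilyl)ethynyl]cyclopentan-1-ol; 18 4-[(tert-butyldimethylsilyl)oxy]benzoyl chloride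
Product: 23 (1S,3R)-1-{(1S,2R,5R)-2-hydroxy-5-methyl-2-(propan-2-yl)-5-[(triethylsilyl)ethynyl]cyclopentyl}-3-methyl-3-(triethylsilyloxy)pent-4-en-1-yl 4-[(tert-butyldimethylsilyl)oxy]benzoate
Conditions: 18 (1.5 equiv), Et3N, DMAP (1 equiv), CH2Cl2, 0 °C → rt
Reagents that add atoms: none
Why: DMAP-catalysed acylation takes place only at the secondary hydroxyl, because the tertiary hydroxyl is too hindered and the other tertiary oxygen is silylated; the carbinol configuration is retained.

Step 13
Reactants: 23 (1S,3R)-1-{(1S,2R,5R)-2-hydroxy-5-methyl-2-(propan-2-yl)-5-[(triethylsilyl)ethynyl]cyclopentyl}-3-methyl-3-(triethylsilyloxy)pent-4-en-1-yl 4-[(tert-butyldimethylsilyl)oxy]benzoate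
Product: 24 (1S,3R)-1-[(1S,2R,5R)-5-ethynyl-2-hydroxy-5-methyl-2-(propan-2-yl)cyclopentyl]-3-hydroxy-3-methylpent-4-en-1-yl 4-hydroxybenzoate
Conditions: n-Bu4NF (4 equiv), AcOH (4 equiv), THF, 0 °C → rt
Reagents that add atoms: none
Why: Fluoride-mediated desilylation removes the alkynyl, tertiary alkyl and aryl silyl groups in one operation, with acetic acid buffering the phenoxide so that the ester neither migrates nor cleaves.

Step 14
Reactants: 24 (1S,3R)-1-[(1S,2R,5R)-5-ethynyl-2-hydroxy-5-methyl-2-(propan-2-yl)cyclopentyl]-3-hydroxy-3-methylpent-4-en-1-yl 4-hydroxybenzoate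
Product: 25 (1S,3R)-1-[(1S,2R,5S)-5-ethenyl-2-hydroxy-5-methyl-2-(propan-2-yl)cyclopentyl]-3-hydroxy-3-methylpent-4-en-1-yl 4-hydroxybenzoate
Conditions: H2 (1 atm), Pd/CaCO3 poisoned with Pb(OAc)2 (Lindlar catalyst), quinoline, EtOAc, rt, stopped after 1 equiv H2
Reagents that add atoms: none
Why: Lindlar semihydrogenation stops at the alkene because the terminal alkyne binds the poisoned palladium far more strongly than the vinyl group; no stereocentre is touched (the quaternary descriptor changes from R to S by priority only).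

Step 15
Reactants: 25 (1S,3R)-1-[(1S,2R,5S)-5-ethenyl-2-hydroxy-5-methyl-2-(propan-2-yl)cyclopentyl]-3-hydroxy-3-methylpent-4-en-1-yl 4-hydroxybenzoate
Product: 26 (3R,3aS,4S,6R,8aS)-3,6-dihydroxy-6,8a-dimethyl-3-(propan-2-yl)-1,2,3,3a,4,5,6,8a-octahydroazulen-4-yl 4-hydroxybenzoate
Conditions: second-generation Grubbs catalyst RuCl2(=CHPh)(PCy3)(SIMes) (10 mol %), degassed toluene (2 mM), 80 °C
Reagents that add atoms: none
Why: Ring-closing metathesis of the two vinyl groups, held cis on the cyclopentane, closes the cis-fused seven-membered ring with loss of ethene; the free tertiary allylic hydroxyl assists the catalyst and the ring size enforces the Z alkene.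

## Compound list

1 | cyclopentane-1,3-dione | O=C1CCC(=O)C1 | starting material
2 | 3-ethoxycyclopent-2-en-1-one | CCOC1=CC(=O)CC1 | intermediate
3 | ethynyl(triethyl)silane | CC[Si](CC)(CC)C#C | starting material
4 | lithium (triethylsilyl)acetylide | [Li]C#C[Si](CC)(CC)CC | intermediate (not isolated)
5 | 3-ethoxy-1-[(triethylsilyl)ethynyl]cyclopent-2-en-1-ol (racemic, formed as its lithium alkoxide) | CCOC1=CC(O)(C#C[Si](CC)(CC)CC)CC1 | intermediate (not isolated)
6 | 3-[(triethylsilyl)ethynyl]cyclopent-2-en-1-one | O=C1C=C(C#C[Si](CC)(CC)CC)CC1 | intermediate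
7 | bromomagnesium (3R)-3-methyl-3-[(triethylsilyl)ethynyl]cyclopent-1-en-1-olate | Br[Mg]OC1=C[C@](C)(C#C[Si](CC)(CC)CC)CC1 | intermediate (not isolated)
8 | trimethyl({(3R)-3-methyl-3-[(triethylsilyl)ethynyl]cyclopent-1-en-1-yl}oxy)silane | C[Si](C)(C)OC1=C[C@](C)(C#C[Si](CC)(CC)CC)CC1 | intermediate
9 | (2E)-3-methylpent-2-en-4-yn-1-ol | OC/C=C(\C)C#C | starting material
10 | [(2S,3S)-3-ethynyl-3-methyloxiran-2-yl]methanol | OC[C@@H]1O[C@@]1(C)C#C | intermediate
11 | (3R)-3-methylpent-4-yne-1,3-diol, present as its aluminate | OCC[C@@](C)(O)C#C | intermediate (not isolated)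
12 | (3R)-3-methylpent-4-ene-1,3-diol | OCC[C@@](C)(O)C=C | intermediate
13 | (3R)-3-methyl-1,3-bis(triethylsilyloxy)pent-4-ene | CC[Si](CC)(CC)OCC[C@@](C)(O[Si](CC)(CC)CC)C=C | intermediate
14 | (3R)-3-methyl-3-(triethylsilyloxy)pent-4-enal | O=CC[C@@](C)(O[Si](CC)(CC)CC)C=C | intermediate
15 | 4-hydroxybenzoic acid | OC(=O)c1ccc(O)cc1 | starting material
16 | tert-butyldimethylsilyl 4-[(tert-butyldimethylsilyl)oxy]benzoate | CC(C)(C)[Si](C)(C)OC(=O)c1ccc(O[Si](C)(C)C(C)(C)C)cc1 | intermediate (not isolated)
17 | 4-[(tert-butyldimethylsilyl)oxy]benzoic acid | CC(C)(C)[Si](C)(C)Oc1ccc(cc1)C(=O)O | intermediate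
18 | 4-[(tert-butyldimethylsilyl)oxy]benzoyl chloride | CC(C)(C)[Si](C)(C)Oc1ccc(cc1)C(=O)Cl | intermediate
19 | lithium (3R)-3-methyl-3-[(triethylsilyl)ethynyl]cyclopent-1-en-1-olate | [Li]OC1=C[C@](C)(C#C[Si](CC)(CC)CC)CC1 | intermediate (not isolated)
20 | dibutyl({(3R)-3-methyl-3-[(triethylsilyl)ethynyl]cyclopent-1-en-1-yl}oxy)borane | CCCCB(CCCC)OC1=C[C@](C)(C#C[Si](CC)(CC)CC)CC1 | intermediate (not isolated)
21 | (2S,3R)-2-[(1S,3R)-1-hydroxy-3-methyl-3-(triethylsilyloxy)pent-4-en-1-yl]-3-methyl-3-[(triethylsilyl)ethynyl]cyclopentan-1-one | O=C1CC[C@@](C)(C#C[Si](CC)(CC)CC)[C@H]1[C@@H](O)C[C@@](C)(O[Si](CC)(CC)CC)C=C | intermediate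
22 | (1R,2S,3R)-2-[(1S,3R)-1-hydroxy-3-methyl-3-(triethylsilyloxy)pent-4-en-1-yl]-3-methyl-1-(propan-2-yl)-3-[(triethylsilyl)ethynyl]cyclopentan-1-ol | CC(C)[C@]1(O)CC[C@@](C)(C#C[Si](CC)(CC)CC)[C@H]1[C@@H](O)C[C@@](C)(O[Si](CC)(CC)CC)C=C | intermediate
23 | (1S,3R)-1-{(1S,2R,5R)-2-hydroxy-5-methyl-2-(propan-2-yl)-5-[(triethylsilyl)ethynyl]cyclopentyl}-3-methyl-3-(triethylsilyloxy)pent-4-en-1-yl 4-[(tert-butyldimethylsilyl)oxy]benzoate | CC(C)[C@]1(O)CC[C@@](C)(C#C[Si](CC)(CC)CC)[C@H]1[C@@H](OC(=O)c1ccc(O[Si](C)(C)C(C)(C)C)cc1)C[C@@](C)(O[Si](CC)(CC)CC)C=C | intermediate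
24 | (1S,3R)-1-[(1S,2R,5R)-5-ethynyl-2-hydroxy-5-methyl-2-(propan-2-yl)cyclopentyl]-3-hydroxy-3-methylpent-4-en-1-yl 4-hydroxybenzoate | CC(C)[C@]1(O)CC[C@@](C)(C#C)[C@H]1[C@@H](OC(=O)c1ccc(O)cc1)C[C@@](C)(O)C=C | intermediate
25 | (1S,3R)-1-[(1S,2R,5S)-5-ethenyl-2-hydroxy-5-methyl-2-(propan-2-yl)cyclopentyl]-3-hydroxy-3-methylpent-4-en-1-yl 4-hydroxybenzoate | CC(C)[C@]1(O)CC[C@@](C)(C=C)[C@H]1[C@@H](OC(=O)c1ccc(O)cc1)C[C@@](C)(O)C=C | intermediate
26 | (3R,3aS,4S,6R,8aS)-3,6-dihydroxy-6,8a-dimethyl-3-(propan-2-yl)-1,2,3,3a,4,5,6,8a-octahydroazulen-4-yl 4-hydroxybenzoate | CC(C)[C@]1(O)CC[C@@]2(C)C=C[C@](C)(O)C[C@H](OC(=O)c3ccc(O)cc3)[C@@H]12 | target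

## Step count, longest linear sequence, risks and fallbacks

Total step count: 15 (fragment A, steps 1–3; fragment B, steps 4–7; fragment C, steps 8–9; union and endgame, steps 10–15).
Longest linear sequence: 10 steps (steps 4–7, then 10–15), which is two thirds of the total.

**Step 3** (copper-catalysed methyl addition to the enynone). The risks are 1,6-addition across the enyne and a modest enantiomeric excess on a five-membered enone. Fallback: build the quaternary centre the other way round and take the absolute configuration from fragment B. Setting out from 4, ZnBr2 gives bromo[(triethylsilyl)ethynyl]zinc F1. This adds 1,4 to 3-methylcyclopent-2-en-1-one F2 under Me3SiOTf activation (Et2O/THF, −40 °C) and gives the racemic silyl enol ether F3 directly. Under the conditions of step 10 it passes through the racemic lithium enolate F4 and the racemic boron enolate F5 and reacts with enantiopure 14. The product is 21 together with the diastereomer F6 that stems from the (S)-enolate; the two are separated by chromatography and the route is rejoined at 21.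

**Step 10** (aldol at an enolate carbon next to a quaternary centre). The risks are low reactivity and the fact that two diastereoselections (enolate face and anti/syn) must both hold. Fallback: a Reformatsky-type coupling instead of a preformed boron enolate. Setting out from 8, N-bromosuccinimide (THF, 0 °C) gives the α-bromo ketone F7. CrCl2 in THF at room temperature reduces it in the presence of 14 to the chromium enolate F8. This adds through a closed, anti-selective transition state and tolerates hindered enolates, and the aldol returns to the route at 21.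

**Step 15** (metathesis between two vinyl groups on fully substituted carbons). The risk is a slow ring closure next to the bulky aroyloxy group, with a free phenol present. Fallback: close the ring before acylation. Setting out from 22, n-Bu4NF gives the alkyne triol F9, and Lindlar semihydrogenation gives the diene triol F10. Ring-closing metathesis with the same ruthenium catalyst gives the bicyclic triol F11. Acylation of its only secondary hydroxyl with 18 (Et3N, DMAP) gives the silyl-protected ester F12, and fluoride removes the phenol silyl ether to come back to the route at 26.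

## Further compounds

F1 | step 3 | bromo[(triethylsilyl)ethynyl]zinc | Br[Zn]C#C[Si](CC)(CC)CC
F2 | step 3 | 3-methylcyclopent-2-en-1-one | CC1=CC(=O)CC1
F3 | step 3 | racemic trimethyl({3-methyl-3-[(triethylsilyl)ethynyl]cyclopent-1-en-1-yl}oxy)silane | C[Si](C)(C)OC1=CC(C)(C#C[Si](CC)(CC)CC)CC1
F4 | step 3 | racemic lithium 3-methyl-3-[(triethylsilyl)ethynyl]cyclopent-1-en-1-olate | [Li]OC1=CC(C)(C#C[Si](CC)(CC)CC)CC1
F5 | step 3 | racemic dibutyl({3-methyl-3-[(triethylsilyl)ethynyl]cyclopent-1-en-1-yl}oxy)borane | CCCCB(CCCC)OC1=CC(C)(C#C[Si](CC)(CC)CC)CC1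
F6 | step 3 | (2R,3S)-2-[(1R,3R)-1-hydroxy-3-methyl-3-(triethylsilyloxy)pent-4-en-1-yl]-3-methyl-3-[(triethylsilyl)ethynyl]cyclopentan-1-one | O=C1CC[C@](C)(C#C[Si](CC)(CC)CC)[C@@H]1[C@H](O)C[C@@](C)(O[Si](CC)(CC)CC)C=C
F7 | step 10 | (2RS,3S)-2-bromo-3-methyl-3-[(triethylsilyl)ethynyl]cyclopentan-1-one | O=C1CC[C@@](C)(C#C[Si](CC)(CC)CC)C1Br
F8 | step 10 | dichlorochromium (3R)-3-methyl-3-[(triethylsilyl)ethynyl]cyclopent-1-en-1-olate | Cl[Cr](Cl)OC1=C[C@](C)(C#C[Si](CC)(CC)CC)CC1
F9 | step 15 | (1R,2S,3R)-2-[(1S,3R)-1,3-dihydroxy-3-methylpent-4-en-1-yl]-3-ethynyl-3-methyl-1-(propan-2-yl)cyclopentan-1-ol | CC(C)[C@]1(O)CC[C@@](C)(C#C)[C@H]1[C@@H](O)C[C@@](C)(O)C=C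
F10 | step 15 | (1R,2S,3S)-2-[(1S,3R)-1,3-dihydroxy-3-methylpent-4-en-1-yl]-3-ethenyl-3-methyl-1-(propan-2-yl)cyclopentan-1-ol | CC(C)[C@]1(O)CC[C@@](C)(C=C)[C@H]1[C@@H](O)C[C@@](C)(O)C=C
F11 | step 15 | (3R,3aS,4S,6R,8aS)-6,8a-dimethyl-3-(propan-2-yl)-1,2,3,3a,4,5,6,8a-octahydroazulene-3,4,6-triol | CC(C)[C@]1(O)CC[C@@]2(C)C=C[C@](C)(O)C[C@H](O)[C@@H]12
F12 | step 15 | (3R,3aS,4S,6R,8aS)-3,6-dihydroxy-6,8a-dimethyl-3-(propan-2-yl)-1,2,3,3a,4,5,6,8a-octahydroazulen-4-yl 4-[(tert-butyldimethylsilyl)oxy]benzoate | CC(C)[C@]1(O)CC[C@@]2(C)C=C[C@](C)(O)C[C@H](OC(=O)c3ccc(O[Si](C)(C)C(C)(C)C)cc3)[C@@H]12
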